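All runs were computed from invented constants; noise was put on by code.

Amounts first: the charge holds the two mirror images in equal strength, and in the winter and dawn runs the right-handed substrate stays near half of the charge while the left-handed substrate falls. The excess therefore hangs on one ratio.

| flask | left-handed substrate | right-handed substrate | gas | free catalyst | added ligand | remark | time |
|---|---|---|---|---|---|---|---|
| winter | 14 mM | 14 mM | 4.1 mM (held) | 7 µM | 42 µM | run made earlier |  |
| dawn | 14 mM | 14 mM | 4.1 mM (held) | 7 µM | 66 µM | run made earlier |  |
| spring | 7 mM | 7 mM | 4.1 mM (held) | 7 µM | 30 µM | run made earlier |  |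
| beta | 14 mM | 14 mM | 4.1 mM (held) | 7.0 µM | 30 µM |  | 15 min |
| theta | 14 mM | 14 mM | 4.1 mM (held) | 7.0 µM | 30 µM |  | 4.0 min |

| run | time / min | right-handed substrate / % | left-handed substrate / % | left-handed product / % |
|---|---|---|---|---|
| winter | 1.33 | 52 | 34 | 16 |
| winter | 2.50 | 49 | 23 | 29 |
| winter | 4.00 | 48 | 16 | 36 |
| winter | 5.00 | 49 | 10 | 41 |
| winter | 6.00 | 50 | 10 | 43 |
| winter | 8.00 | 50 | 6 | 49 |
| winter | 10.0 | 48 | 2 | 48 |
| dawn | 0.500 | 51 | 45 | 6 |
| dawn | 1.33 | 49 | 34 | 17 |
| dawn | 2.50 | 47 | 26 | 26 |
| dawn | 4.00 | 47 | 16 | 35 |
| dawn | 5.00 | 50 | 11 | 39 |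
| dawn | 8.00 | 47 | 4 | 44 |
| dawn | 10.0 | 51 | 3 | 48 |
| spring | 0.667 | 52 | 38 | 10 |
| spring | 1.33 | 50 | 30 | 23 |
| spring | 2.50 | 46 | 15 | 32 |
| spring | 5.00 | 48 | 5 | 43 |
| spring | 10.0 | 47 | 2 | 45 |

(readings scatter by 1.5 percentage points)

- free catalyst is single-handed; left-handed substrate and right-handed substrate are mirror images of each other, charged as a racemate, each of them at the stated concentration
- at the start none of the gas is in solution
- an excess is below zero if the other one leads

* which of the two ends with the higher excess of right-handed substrate over left-handed substrate among what is left of the two ("neither" if they lie within 2 percentage points) (beta / theta / neither)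
* excess of right-handed substrate over left-handed substrate among what is left of the two at the end, beta
* excess of right-handed substrate over left-handed substrate among what is left of the two at the end, theta

We call n = ln([right-handed substrate]/[left-handed substrate]) the clock; it starts at nought and, if the left-handed substrate decays first-order (pseudo-first-order, while the catalyst holds), it rises evenly. The excess is the difference of the two substrates over their sum. Early on that is about 0.5 times the clock, and late its gap to full excess is about 2 times [left-handed substrate]/[right-handed substrate]; the difference over the sum joins both ends.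

The winter and dawn readings at 4.00 min give a first rate of 0.272 min⁻¹. Beta's clock then stands at 4.08, well on the late side, which gives 96.7%. Theta's stands at 1.09, in the middle, where the joined form gives 49.6%.

The weak link is that rate, since it rests on two left-handed readings, each with a scatter of 1.5 percentage points. Adding the pair at 5.00 min gives the clock rate, the rise of n per minute, of 0.291 min⁻¹. We commit to 97.5% for beta and 52.4% for theta, so beta ends higher. Winter and dawn differ in added ligand yet read alike, so we carry the rate to 30 µM, which no run tests at 14 mM.

The forecast, holding the right-handed substrate “essentially unreactive”, names beta, with 97% and 51%.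

The simulation gives beta, with 95.4% for beta and 59.9% for theta.

    free catalyst + left-handed substrate ⇌ catalyst intermediate A (K = 38.0 M⁻¹, k = 70000 M⁻¹ s⁻¹)
    free catalyst + right-handed substrate ⇌ catalyst intermediate B (K = 24.0 M⁻¹, k = 18000 M⁻¹ s⁻¹)
    reagent + catalyst intermediate A → free catalyst + left-handed product (k = 20000 M⁻¹ s⁻¹)
    reagent + catalyst intermediate B → free catalyst + right-handed product (k = 380 M⁻¹ s⁻¹)
    gas ⇌ reagent, rate k5*(csat - [reagent]) (kL = 0.0920 s⁻¹)
    2 free catalyst → spent catalyst (k = 1100 M⁻¹ s⁻¹)
    free catalyst + added ligand ⇌ idle complex (K = 22000 M⁻¹, k = 4800 M⁻¹ s⁻¹)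

Read back through the clock, theta averaged 0.346 min⁻¹ and beta 0.250 min⁻¹, against the 0.291 min⁻¹ we carried, so the average rate of the longer flask was lower than that of the shorter. The gap between the two flasks is mainly the difference in time: given beta's 15 min, theta's charge reaches 95.4%. The neighbour flask, theta with 0.028 mM of free catalyst, 4.00 times the charge, averages 0.772 min⁻¹, which is 2.65 times our clock rate, and ends at an excess of 91.3%.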